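**Retrosynthetic overview**
- 17 ⇒ 16 + 2: the isobutyryl group at C1 of the central ring goes on last, by Friedel–Crafts acylation of the only free ring CH.
- 16 ⇒ 14: the C5–C6 bond of the central ring is cut; the arene is the carbocyclic isomer of a 4-hydroxy-2-pyranone (lactone opening, then Dieckmann closure), so the central ring is the last ring formed.
- Feature: C3–C4–C5 of the central ring plus the two bridge CH2 groups are a symmetric 1,5-di(Fil)pentan-3-one (9), and C6–C1–C2 are a malonyl unit; 14 ⇒ 9 + malonyl dichloride 11 (pyranone ring, formed second).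
- 9 ⇒ two isobutyrylfilicinic acids 5 + divinyl ketone (from 6); 5 ⇒ phloroglucinol 1 by C-acylation and geminal C-methylation (outer rings first).

Key step: step 6

Remark: the target has no stereocentre and is achiral (every ring carbon is sp2 or carries two methyl groups), so no stereocontrol is needed; enol tautomers are written as in the target SMILES.
Abbreviations: Fil = 2,6-dihydroxy-3,3-dimethyl-5-(2-methylpropanoyl)-4-oxocyclohexa-1,5-dien-1-yl (isobutyrylfilicinic acid bonded through its former ring CH carbon); central ring numbering: C1 acyl, C2/C4/C6 OH, C3/C5 CH2–Fil.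

**Step 1**
Reactants: 1 phloroglucinol; 2 isobutyryl chloride
Product: 3 1-(2,4,6-trihydroxyphenyl)-2-methylpropan-1-one (phlorisobutyrophenone)
Conditions: AlCl3 (3.5 equiv), PhNO2/CH2Cl2, 0 °C → rt; ice/1 M HCl
Reagents that add atoms: none
Why: Friedel–Crafts acylation of the electron-rich arene; the C-acyl group deactivates the ring, so mono-acylation should prevail.

**Step 2**
Reactants: 3 phlorisobutyrophenone
Product: 5 isobutyrylfilicinic acid (3,5-dihydroxy-4,4-dimethyl-2-(2-methylpropanoyl)cyclohexa-2,5-dien-1-one), via C-monomethyl phlorisobutyrophenone 4 (not isolated)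
Conditions: NaOMe (3.5 equiv), MeI (2.5 equiv), MeOH, 0 °C → rt; 1 M HCl; chromatography/crystallisation
Reagents that add atoms: iodomethane, CI
Why: Dearomative geminal C-methylation of the phloroglucinolate at one ring CH (C-alkylation of an ambident polyphenolate in methanol) gives the filicinic acid core; under- and over-methylated congeners are the expected separable by-products.

**Step 3**
Reactants: 5 isobutyrylfilicinic acid (3 equiv); 6 1,5-dichloropentan-3-one
Product: 9 1,5-di(Fil)pentan-3-one, via divinyl ketone 7 (not isolated), via mono-adduct enone 8 (not isolated)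
Conditions: NaOMe (8 equiv), MeOH, slow addition of 6 at 0 °C, then 50 °C; 1 M HCl; excess 5 recovered
Reagents that add atoms: none
Why: Base releases divinyl ketone by double dehydrochlorination and the ring CH of the filicinate (a vinylogous acid carbon) adds to it in two Michael reactions; excess donor and a methoxide medium in which conjugate additions are reversible should steer 8 away from spiro-annulation at its alkylated ring carbon toward the 2:1 adduct, in which both rings stay fully enolised and ionised.

**Step 4**
Reactants: 9 1,5-di(Fil)pentan-3-one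
Product: 10 3-(trimethylsilyloxy)-1,5-di(Fil′)pent-2-ene (Fil′ = Fil with both OH groups as OSiMe3; enol ether geometry not controlled, either isomer serves)
Conditions: TMSOTf (5.5 equiv), Et3N (8 equiv), CH2Cl2, 0 °C → rt; pentane trituration, filtration, concentration; crude used at once
Reagents that add atoms: trimethylsilyl trifluoromethanesulfonate, C[Si](C)(C)OS(=O)(=O)C(F)(F)F
Why: Silylation of the four acidic enol OH groups and amine/silyl triflate enolisation of the dialkyl ketone (silyl enol ether formation); capping both enol oxygens beside each side chain removes the hemiketal ring–chain option, and the symmetric ketone admits only one regioisomer.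

**Step 5**
Reactants: 10 pentakis-silylated enol ether; 11 malonyl dichloride
Product: 14 4-hydroxy-5-(Fil-methyl)-6-(2-Fil-ethyl)-2H-pyran-2-one, via silylated acyl chloride 12 (not isolated), via silylated pyranone 13 (not isolated)
Conditions: 11 (1.1 equiv), Et2O, −78 °C → rt; then THF/1 M HCl, rt
Reagents that add atoms: none
Why: Annulation of a silyl enol ether with malonyl dichloride to a 4-hydroxy-2-pyranone: C-acylation at the enol ether CH gives 12, its enolised 1,3-diketone closes the lactone on the second COCl (6-exo-trig), and aqueous acid removes the silyl groups of 13; the outer rings carry neither free OH nor ring CH, and the symmetry of 9 fixes the regiochemistry.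

**Step 6**
Reactants: 14 4-hydroxy-5-(Fil-methyl)-6-(2-Fil-ethyl)-2H-pyran-2-one
Product: 16 2,4-bis(Fil-methyl)benzene-1,3,5-triol, via methyl diketo ester 15 (not isolated)
Conditions: Mg(OMe)2 (5 equiv), MeOH, 65 °C; then NaOMe (10 equiv), 110 °C (sealed tube), Ar; 1 M HCl, 0 °C
Reagents that add atoms: none
Why: Proposed new method: methoxide attacks the lactone carbonyl of 14 and expels the enolate of the former ketone carbon, giving methyl 3,5-dioxo ester 15, in which one arm sits on the carbon between the ketones and the other on the alpha-CH2 of the terminal ketone; reversible deprotonation of that alpha-CH2 lets it attack the ester carbon, expel methoxide and form the C5–C6 bond, and the resulting cyclohexane-1,3,5-trione tautomerises to the phloroglucinol. The closest known reaction types are the alkoxide-mediated conversion of simple 6-alkyl-4-hydroxy-2-pyranones into phloroglucinols and the Dieckmann/Claisen cyclisation of 3,5-diketo esters to cyclohexane-1,3,5-triones, neither shown with a substituted nucleophilic CH2 and enol-bearing side arms. The ring closes in a 6-(enolendo)-exo-trig mode. No stereocentre is formed, and the labile CH of 15 disappears on aromatisation. The step needs C-closure instead of O-closure back to the pyranone: the singly activated alpha-CH2 is the only carbon that can reach the ester through a six-membered transition state (aldol alternatives would need four-membered rings), re-lactonisation is reversible under alkoxide, and aromatisation with ionisation of the new phenol should make the carbocycle the thermodynamic sink. The two outer rings are present as delocalised filicinate anions, which should neither add alkoxide nor act as carbon nucleophiles, because their ring carbons are fully substituted.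

**Step 7**
Reactants: 16 2,4-bis(Fil-methyl)benzene-1,3,5-triol; 2 isobutyryl chloride
Product: 17 1-[2,4,6-trihydroxy-3,5-bis(Fil-methyl)phenyl]-2-methylpropan-1-one (onind, target)
Conditions: AlCl3 (8 equiv), 2 (1.3 equiv), PhNO2/CH2Cl2, 0 °C → rt; ice/1 M HCl
Reagents that add atoms: none
Why: Friedel–Crafts acylation at the only unsubstituted position of the very electron-rich central ring; the outer rings have no ring CH and their enol oxygens are tied up as aluminium chelates, so any O-acylation should be reversed on acidic work-up.

**Compound list**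
1 | phloroglucinol | Oc1cc(O)cc(O)c1 | starting material
2 | isobutyryl chloride | CC(C)C(Cl)=O | starting material
3 | 1-(2,4,6-trihydroxyphenyl)-2-methylpropan-1-one (phlorisobutyrophenone) | CC(C)C(=O)c1c(O)cc(O)cc1O | intermediate
4 | 1-(2,4,6-trihydroxy-3-methylphenyl)-2-methylpropan-1-one (not isolated) | CC(C)C(=O)c1c(O)cc(O)c(C)c1O | intermediate
5 | isobutyrylfilicinic acid | CC(C)C(=O)C1=C(O)C=C(O)C(C)(C)C1=O | intermediate
6 | 1,5-dichloropentan-3-one | O=C(CCCl)CCCl | starting material
7 | penta-1,4-dien-3-one (divinyl ketone, not isolated) | C=CC(=O)C=C | intermediate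
8 | 5-(Fil)pent-1-en-3-one (mono-adduct, not isolated) | C=CC(=O)CCC1=C(O)C(C)(C)C(=O)C(C(=O)C(C)C)=C1O | intermediate
9 | 1,5-di(Fil)pentan-3-one | O=C(CCC1=C(O)C(C)(C)C(=O)C(C(=O)C(C)C)=C1O)CCC1=C(O)C(C)(C)C(=O)C(C(=O)C(C)C)=C1O | intermediate
10 | 3-(trimethylsilyloxy)-1,5-di(Fil′)pent-2-ene, all four enol OH as OSiMe3, E/Z mixture | C[Si](C)(C)OC(=CCC1=C(O[Si](C)(C)C)C(C)(C)C(=O)C(C(=O)C(C)C)=C1O[Si](C)(C)C)CCC1=C(O[Si](C)(C)C)C(C)(C)C(=O)C(C(=O)C(C)C)=C1O[Si](C)(C)C | intermediate
11 | malonyl dichloride | O=C(Cl)CC(=O)Cl | starting material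
12 | 7-(Fil′)-4-(Fil′-methyl)-3,5-dioxoheptanoyl chloride (not isolated; C4 labile) | O=C(Cl)CC(=O)C(CC1=C(O[Si](C)(C)C)C(C)(C)C(=O)C(C(=O)C(C)C)=C1O[Si](C)(C)C)C(=O)CCC1=C(O[Si](C)(C)C)C(C)(C)C(=O)C(C(=O)C(C)C)=C1O[Si](C)(C)C | intermediate
13 | 4-hydroxy-5-(Fil′-methyl)-6-(2-Fil′-ethyl)-2H-pyran-2-one (not isolated) | O=C1C=C(O)C(CC2=C(O[Si](C)(C)C)C(C)(C)C(=O)C(C(=O)C(C)C)=C2O[Si](C)(C)C)=C(CCC2=C(O[Si](C)(C)C)C(C)(C)C(=O)C(C(=O)C(C)C)=C2O[Si](C)(C)C)O1 | intermediate
14 | 4-hydroxy-5-(Fil-methyl)-6-(2-Fil-ethyl)-2H-pyran-2-one | O=C1C=C(O)C(CC2=C(O)C(C)(C)C(=O)C(C(=O)C(C)C)=C2O)=C(CCC2=C(O)C(C)(C)C(=O)C(C(=O)C(C)C)=C2O)O1 | intermediate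
15 | methyl 7-(Fil)-4-(Fil-methyl)-3,5-dioxoheptanoate (not isolated; C4 enolisable, racemic) | COC(=O)CC(=O)C(CC1=C(O)C(C)(C)C(=O)C(C(=O)C(C)C)=C1O)C(=O)CCC1=C(O)C(C)(C)C(=O)C(C(=O)C(C)C)=C1O | intermediate
16 | 2,4-bis(Fil-methyl)benzene-1,3,5-triol | CC1(C)C(=O)C(C(=O)C(C)C)=C(O)C(Cc2c(O)cc(O)c(CC3=C(O)C(C)(C)C(=O)C(C(=O)C(C)C)=C3O)c2O)=C1O | intermediate
17 | onind, 1-[2,4,6-trihydroxy-3,5-bis(Fil-methyl)phenyl]-2-methylpropan-1-one | CC(C)C(=O)C1=C(O)C(Cc2c(O)c(CC3=C(O)C(C)(C)C(=O)C(C(=O)C(C)C)=C3O)c(O)c(C(=O)C(C)C)c2O)=C(O)C(C)(C)C1=O | target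

**Step count**
Total: 7 steps. Longest linear sequence: 7 steps (1 → 3 → 5 → 9 → 10 → 14 → 16 → 17).

**Steps most likely to fail**

1. Step 6 (Proposed new method). The pyranone may persist as its unreactive 4-oxido anion, so that lactone opening stalls. Once open, retro-Claisen scission of 15 (back to ketone 9 and dimethyl malonate) or re-lactonisation may outpace deprotonation of the singly activated CH2. Prolonged hot alkoxide may also strip an isobutyryl group or scramble the methylene bridges of 16 by retro-Michael fragmentation. The fallback is the known formaldehyde methylene-bridging of acylphloroglucinols. It sets out from 5 and 3: 5 (2.2 equiv), 3 (1 equiv) and aqueous formaldehyde (2 equiv) in dilute aqueous KOH, 0 °C → rt, then acidification. Knoevenagel condensation of 5 should give the isobutyrylfilicinic acid methylene quinone methide F1, which the free ring CH positions of 3 trap in Michael fashion, first to the mono-bridged dimer 3-(Fil-methyl)phlorisobutyrophenone F2 and then, with a second F1, to 17. The fallback rejoins the route at 17 and makes steps 3–7 unnecessary; the symmetric Fil–CH2–Fil dimer is the expected by-product to be separated.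

2. Step 5. The bifunctional acid chloride may acylate the silylated enol oxygens of the outer rings, or oligomerise through its ketene, before it reaches the enol ether carbon. Premature loss of silyl groups would expose the ketone to HCl-driven hemiketal and spiroketal formation. The fallback sets out from 10 and separates C-acylation from lactonisation. Zinc chloride-promoted C-acylation of the silyl enol ether with the monofunctional methyl 3-chloro-3-oxopropanoate (Et2O/CH2Cl2, 0 °C → rt) should give the tetrakis-O-silyl methyl diketo ester F3. Mild aqueous acid then frees 15, which is lactonised with DBU in toluene at reflux (loss of methanol) and so rejoins the route at 14. Since 15 is the species that step 6 passes through, it could also be submitted directly to the step 6 conditions.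

3. Step 3. Ring closure of 8 by a second, intramolecular Michael addition at its already substituted ring carbon (spiro-annulation) may outrun the intermolecular addition and fail to revert. The fallback sets out from 5 and commercial diethyl 3-oxopentanedioate and avoids any enone. Ketalisation (ethylene glycol, TsOH, benzene, azeotropic water removal) gives diethyl 2,2'-(1,3-dioxolane-2,2-diyl)diacetate F4. DIBAL-H (CH2Cl2, −78 °C) gives 2,2'-(1,3-dioxolane-2,2-diyl)diacetaldehyde F5. Three-component reductive alkylation of 5 (2 equiv) with F5, Hantzsch ester (2.2 equiv) and catalytic L-proline (CH2Cl2, rt) should give 2,2-bis[2-(Fil)ethyl]-1,3-dioxolane F6: Knoevenagel condensation is followed by transfer hydrogenation of each alkylidene, so each ring carbon is alkylated once. Aqueous HCl/THF then removes the ketal and rejoins the route at 9.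

**Further compounds**
F1 | step 6 | isobutyrylfilicinic acid methylene quinone methide (exocyclic C=CH2 at the former ring CH carbon) | C=C1C(=O)C(C)(C)C(=O)C(C(=O)C(C)C)=C1O
F2 | step 6 | 3-(Fil-methyl)phlorisobutyrophenone | CC(C)C(=O)c1c(O)cc(O)c(CC2=C(O)C(C)(C)C(=O)C(C(=O)C(C)C)=C2O)c1O
F3 | step 5 | methyl 7-(Fil′)-4-(Fil′-methyl)-3,5-dioxoheptanoate (tetrakis-O-TMS) | COC(=O)CC(=O)C(CC1=C(O[Si](C)(C)C)C(C)(C)C(=O)C(C(=O)C(C)C)=C1O[Si](C)(C)C)C(=O)CCC1=C(O[Si](C)(C)C)C(C)(C)C(=O)C(C(=O)C(C)C)=C1O[Si](C)(C)C
F4 | step 3 | diethyl 2,2'-(1,3-dioxolane-2,2-diyl)diacetate | CCOC(=O)CC1(CC(=O)OCC)OCCO1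
F5 | step 3 | 2,2'-(1,3-dioxolane-2,2-diyl)diacetaldehyde | O=CCC1(CC=O)OCCO1
F6 | step 3 | 2,2-bis[2-(Fil)ethyl]-1,3-dioxolane | CC(C)C(=O)C1=C(O)C(CCC2(CCC3=C(O)C(C)(C)C(=O)C(C(=O)C(C)C)=C3O)OCCO2)=C(O)C(C)(C)C1=O
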